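## Retrosynthetic overview

1. The strategy rests on the dihydrofuran ring O1–C2–C3–C3a=C7a fused to the acyl trione ring (C3a, C4=O, C5Me2, C6=O, C7 bearing acyl carbon C8, C7a). Its bonds C3–C3a and O1–C2 are those of a (3+2) adduct between the C3a–C7a–O dicarbonyl unit and a vinyl group whose substituent is the carbinol carbon C1' of (R)-linalool.
2. Key disconnection: oxidative radical (3+2) annulation of 2-isobutyryl-4,4-dimethylcyclohexane-1,3,5-trione with (R)-5-methyl-5-vinyldihydrofuran-2(3H)-one (C3–C3a first, then O1–C2).
3. The γ-lactone masks the electron-rich trisubstituted alkene during the radical step; it is reopened at the end by reduction to the lactol and Wittig isopropylidenation.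
4. Trione: phloroglucinol, Friedel–Crafts isobutyrylation, dearomative gem-dimethylation with two equivalents of iodomethane. Lactone: (R)-linalool, selective ozonolysis, lactol oxidation.
5. Ring order: six-membered carbocycle (bought as arene, dearomatised in step 2), temporary lactone ring (steps 3 and 4), dihydrofuran ring (step 5), lactone ring opened (steps 6 and 7).

Key step: step 5

Assumption: commercial (R)-(−)-linalool of high enantiomeric purity is used and no bond to its carbinol carbon is made or broken, so it becomes C1' (R) unchanged; all acyl trione compounds are tautomeric and are written in one enol form.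

## Route

Step 1
Reactants: 1 phloroglucinol (anhydrous); 2 isobutyryl chloride
Product: 3 2-methyl-1-(2,4,6-trihydroxyphenyl)propan-1-one
Conditions: AlCl3 (4 equiv), PhNO2/CH2Cl2, 0 °C → 60 °C; then ice/aq. HCl
Reagents that add atoms: none
Why: Friedel–Crafts acylation of the threefold-activated symmetrical ring, in which all three ring positions are equivalent and the aluminium-chelated aryl ketone formed first is deactivated against a second acylation.

Step 2
Reactants: 3 2-methyl-1-(2,4,6-trihydroxyphenyl)propan-1-one; 4 iodomethane (first equivalent)
Product: 6 2-isobutyryl-4,4-dimethylcyclohexane-1,3,5-trione (enol form), via mono-C-methyl ketone 5 (not isolated)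
Conditions: NaOMe (4 equiv), MeI (2.2 equiv in all), MeOH, 0 °C → rt; aq. HCl; chromatography
Reagents that add atoms: iodomethane (second equivalent, which supplies the second C-methyl group), CI
Why: Dearomative double C-methylation of the phloroglucinol polyanion (the classical route to acylfilicinic acids), in which the first equivalent of iodomethane alkylates the soft ring carbon between two oxygens rather than oxygen in methanol to give 5, the second equivalent enters at the same, already methylated carbon to give the non-aromatic gem-dimethyl trione, and the limited amount of iodomethane holds back methylation at the remaining ring CH.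

Step 3
Reactants: 7 (R)-linalool
Product: 10 (5R)-5-methyl-5-vinyltetrahydrofuran-2-ol (lactol; both anomers), via secondary ozonide 8 (not isolated), via hydroxy aldehyde 9 (not isolated)
Conditions: O3 (1 equiv, Sudan Red 7B as end-point indicator), CH2Cl2, −78 °C; then Me2S, −78 °C → rt
Reagents that add atoms: ozone, O=[O+][O-]
Why: Chemoselective ozonolysis, in which electrophilic ozone cleaves the electron-rich trisubstituted alkene much faster than the monosubstituted vinyl group, the dye marks the end point, and the γ-hydroxy aldehyde set free on reduction closes to the five-membered lactol with the carbinol centre untouched.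

Step 4
Reactants: 10 (5R)-5-methyl-5-vinyltetrahydrofuran-2-ol
Product: 11 (R)-5-methyl-5-vinyldihydrofuran-2(3H)-one
Conditions: TEMPO (2,2,6,6-tetramethylpiperidin-1-oxyl, 0.1 equiv), PhI(OAc)2 (1.3 equiv), CH2Cl2, rt
Reagents that add atoms: none
Why: Oxoammonium (TEMPO/PhI(OAc)2) oxidation of the hemiacetal C–H turns the lactol into the lactone, while the vinyl group and the tertiary C–O bond are inert, so the configuration is retained.

Step 5
Reactants: 6 2-isobutyryl-4,4-dimethylcyclohexane-1,3,5-trione; 11 (R)-5-methyl-5-vinyldihydrofuran-2(3H)-one (3 equiv, excess recovered)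
Product: 12 (2S)-7-[(Z)-1-hydroxy-2-methylpropylidene]-5,5-dimethyl-2-[(2R)-2-methyl-5-oxooxolan-2-yl]-2,3-dihydro-1-benzofuran-4,6(5H,7H)-dione
Conditions: Mn(OAc)3·2H2O (2.1 equiv), Cu(OAc)2·H2O (0.3 equiv), degassed AcOH, 25 → 45 °C, Ar; chromatography (removal of the C2 epimer and of any regioisomer)
Reagents that add atoms: none
Why: Trivalent manganese oxidises the enolised trione 6 to a radical that reacts at C3a (the only ring carbon carrying hydrogen; C7 is fully substituted and shielded by the acyl group), this radical adds to the unsubstituted CH2 terminus of the vinyl group of 11 to form C3–C3a, and divalent copper (turned over by Mn(OAc)3) oxidises the resulting secondary C2 radical, which the C7a oxygen captures before C3a loses its proton. The closest known reaction type is the Mn(OAc)3-mediated oxidative (3+2) annulation of 1,3-dicarbonyl compounds (acetylacetone, cyclohexane-1,3-diones) with alkenes to 2,3-dihydrofurans. The one ring formed, O1–C2–C3–C3a=C7a, closes by five-membered C–O bond formation of the C7a oxygen onto the oxidised C2 centre (5-exo with respect to C2, the C3a=C7a bond lying inside the ring), either by cation capture or by reductive elimination from a trivalent organocopper chelate. C2 is the only new stereocentre and is set in this C–O closure under 1,2-induction from the quaternary C1'; since the three C1' substituents differ little in size both C2 epimers are expected, and the (2S) compound 12 is to be separated by chromatography and its configuration secured by X-ray analysis or correlation with the final product. The step needs closure through the C7a oxygen and not the C4 oxygen: in the adduct formed first C3a is sp3, so C4=O is an isolated ketone beside quaternary C5 whereas the C7a oxygen belongs to the chelated acyl-enol (the more electron-rich oxygen, giving a delocalised oxocarbenium ion on attack), and the cross-conjugated dienol tautomer likewise keeps its ring carbonyl at C7a, but this preference is not assured and the other regioisomer is to be expected as a by-product. The lactone keeps the nucleophilic trisubstituted alkene of linalool away from the electrophilic radical and is inert to Mn(OAc)3 in acetic acid, and the alkene is used in excess because the product still carries an oxidisable acyl-enol.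

Step 6
Reactants: 12 the (2S,1'R) dihydrofuran lactone
Product: 14 (2S)-2-[(2R)-5-hydroxy-2-methyloxolan-2-yl]-7-[(Z)-1-hydroxy-2-methylpropylidene]-5,5-dimethyl-2,3-dihydro-1-benzofuran-4,6(5H,7H)-dione (lactol; both anomers), via lithium enolate 13 (not isolated)
Conditions: LiN(SiMe3)2 (1.05 equiv), THF, −78 °C; then iBu2AlH (1.3 equiv), THF/CH2Cl2, −78 °C; MeOH, then aq. KNaC4H4O6/NH4Cl
Reagents that add atoms: none
Why: Partial reduction of a lactone with iBu2AlH at low temperature after in situ protection of the acidic acyl-enol as its lithium enolate, whose charge is spread over the C8 and C6 oxygens and, through C7a=C3a, the C4 oxygen, so that only the lactone carbonyl accepts hydride and the tetrahedral aluminium hemiacetal survives until work-up.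

Step 7
Reactants: 14 the lactol
Product: 16 (2S)-2-[(2R)-2-hydroxy-6-methylhept-5-en-2-yl]-7-[(Z)-1-hydroxy-2-methylpropylidene]-5,5-dimethyl-2,3-dihydro-1-benzofuran-4,6(5H,7H)-dione (target), via open-chain hydroxy aldehyde 15 (not isolated)
Conditions: iPrPPh3I (5 equiv), n-BuLi (4.8 equiv), THF, 0 °C; add 14 at −78 °C → rt; aq. NaH2PO4 (pH 5–6)
Reagents that add atoms: isopropyltriphenylphosphonium iodide, CC(C)[P+](c1ccccc1)(c1ccccc1)c1ccccc1.[I-] (used as its ylide isopropylidenetriphenylphosphorane, CC(C)=P(c1ccccc1)(c1ccccc1)c1ccccc1)
Why: Wittig olefination of the lactol through its ring-opened hydroxy aldehyde form, in which excess ylide first deprotonates the enol and the lactol hydroxyl, the symmetrical isopropylidene ylide raises no alkene geometry question, and neither C2 nor C1' carries an acidic hydrogen that the basic medium could remove.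

## Compound list

1 | phloroglucinol (benzene-1,3,5-triol) | Oc1cc(O)cc(O)c1 | starting material
2 | isobutyryl chloride | CC(C)C(Cl)=O | starting material
3 | 2-methyl-1-(2,4,6-trihydroxyphenyl)propan-1-one | CC(C)C(=O)c1c(O)cc(O)cc1O | intermediate
4 | iodomethane | CI | starting material
5 | 2-methyl-1-(2,4,6-trihydroxy-3-methylphenyl)propan-1-one (mono-C-methyl ketone, not isolated) | CC(C)C(=O)c1c(O)cc(O)c(C)c1O | intermediate
6 | 2-isobutyryl-4,4-dimethylcyclohexane-1,3,5-trione (enol form) | CC(C)C(=O)C1=C(O)CC(=O)C(C)(C)C1=O | intermediate
7 | (R)-linalool | CC(C)=CCC[C@@](C)(O)C=C | starting material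
8 | secondary ozonide of the trisubstituted alkene, 5-[(3R)-3-hydroxy-3-methylpent-4-en-1-yl]-3,3-dimethyl-1,2,4-trioxolane (not isolated) | CC1(C)OOC(CC[C@@](C)(O)C=C)O1 | intermediate
9 | (R)-4-hydroxy-4-methylhex-5-enal (not isolated) | O=CCC[C@@](C)(O)C=C | intermediate
10 | (5R)-5-methyl-5-vinyltetrahydrofuran-2-ol (both anomers) | OC1CC[C@@](C)(O1)C=C | intermediate
11 | (R)-5-methyl-5-vinyldihydrofuran-2(3H)-one | O=C1CC[C@@](C)(O1)C=C | intermediate
12 | (2S)-7-[(Z)-1-hydroxy-2-methylpropylidene]-5,5-dimethyl-2-[(2R)-2-methyl-5-oxooxolan-2-yl]-2,3-dihydro-1-benzofuran-4,6(5H,7H)-dione | O=C1CC[C@@](C)(O1)[C@@H]3CC2=C(O3)/C(=C(/O)C(C)C)C(=O)C(C)(C)C2=O | intermediate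
13 | lithium enolate of 12 (not isolated) | [Li+].O=C1CC[C@@](C)(O1)[C@@H]3CC2=C(O3)/C(=C(/[O-])C(C)C)C(=O)C(C)(C)C2=O | intermediate
14 | (2S)-2-[(2R)-5-hydroxy-2-methyloxolan-2-yl]-7-[(Z)-1-hydroxy-2-methylpropylidene]-5,5-dimethyl-2,3-dihydro-1-benzofuran-4,6(5H,7H)-dione (both anomers) | OC1CC[C@@](C)(O1)[C@@H]3CC2=C(O3)/C(=C(/O)C(C)C)C(=O)C(C)(C)C2=O | intermediate
15 | (4R)-4-hydroxy-4-[(2S)-7-(1-hydroxy-2-methylpropylidene)-5,5-dimethyl-4,6-dioxo-2,3,4,5,6,7-hexahydro-1-benzofuran-2-yl]pentanal (not isolated) | O=CCC[C@@](C)(O)[C@@H]1CC2=C(O1)/C(=C(/O)C(C)C)C(=O)C(C)(C)C2=O | intermediate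
16 | (2S)-2-[(2R)-2-hydroxy-6-methylhept-5-en-2-yl]-7-[(Z)-1-hydroxy-2-methylpropylidene]-5,5-dimethyl-2,3-dihydro-1-benzofuran-4,6(5H,7H)-dione | CC(C)=CCC[C@@](C)(O)[C@@H]1CC2=C(O1)/C(=C(/O)C(C)C)C(=O)C(C)(C)C2=O | target

## Step count and risks

Total step count: 7.
Longest linear sequence: 5 steps (7 → 10 → 11 → 12 → 14 → 16; the branch 1 → 3 → 6 → 12 → 14 → 16 is equally long).

The three steps most likely to fail:

**Step 5.** Three processes threaten it:
- ring closure through the C4 oxygen instead of the C7a oxygen;
- poor facial selectivity in the C–O bond formation at C2;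
- slow addition of the radical to the hindered vinyl group, which would let oxidative self-coupling of the trione, further oxidation of the product's acyl-enol, or β-hydride loss from the C2 organocopper take over.

The fallback sets out from 6 and comes back to the route at 16. It makes the same two bonds by polar chemistry with C2 fixed beforehand. Sharpless asymmetric epoxidation of geraniol (Ti(OiPr)4, D-(−)-diethyl tartrate, t-BuOOH, 4 Å molecular sieves, CH2Cl2, −20 °C) should give (2R,3R)-2,3-epoxygeraniol F1. PPh3, I2 and imidazole turn it into the epoxy iodide F2. Alkylation of the sodium enolate of 6 (NaOMe, MeOH, 0 °C → rt) at C3a gives the C3a-alkylated trione epoxide F3. The C7a enolate oxygen then opens the epoxide at its secondary carbon in a 5-exo-tet closure with inversion (same pot, or K2CO3, MeOH). This delivers 16 directly with C2 (S) and C1' (R) both derived from the epoxide, and steps 6 and 7 fall away. The model is the tandem C-alkylation/O-cyclisation of cyclic 1,3-diones with 2,3-epoxy halides of the epichlorohydrin type. Competition between O- and C-alkylation and, again, between the two enolate oxygens in the closure would have to be watched.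

**Step 6.** Hydride may be delivered to the conjugated carbonyls despite the enolate (incomplete deprotonation, aluminium-assisted activation), or the lactol may be over-reduced through its open aldehyde form. The fallback sets out from 10 and comes back at 14. It moves the redox adjustment ahead of the annulation, so that no hydride reagent meets the acyl-enol system. Lactol 10 is converted (MeOH, pyridinium p-toluenesulfonate) into the methyl acetal (5R)-2-methoxy-5-methyl-5-vinyltetrahydrofuran F4. F4 is annulated with 6 under the conditions of step 5 (Mn(OAc)3·2H2O, Cu(OAc)2·H2O, AcOH buffered with NaOAc, or MeOH as solvent) to the annulated methyl acetal F5, with the C2 epimers separated at this stage. Mild hydrolysis (AcOH/H2O/THF, rt) then gives 14.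

**Step 7.** The hindered, strongly basic secondary ylide may act only as a base toward the doubly deprotonated substrate, so that olefination of the small equilibrium amount of open aldehyde stalls. The fallback sets out from 14 and comes back at 16. Methylenation with the unhindered ylide Ph3P=CH2 (MePPh3Br, KOC(CH3)3, THF) gives the terminal alkene F6. Cross-metathesis of F6 with 2-methylbut-2-ene (as co-solvent, CH2Cl2, 40 °C, second-generation Grubbs catalyst) then builds the trisubstituted alkene of 16.

## Further compounds

F1 | step 5 | (2R,3R)-2,3-epoxygeraniol, [(2R,3R)-3-methyl-3-(4-methylpent-3-en-1-yl)oxiran-2-yl]methanol | CC(C)=CCC[C@@](C)(O1)[C@H]1CO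
F2 | step 5 | (2S,3R)-2-(iodomethyl)-3-methyl-3-(4-methylpent-3-en-1-yl)oxirane (same spatial arrangement as F1) | CC(C)=CCC[C@@](C)(O1)[C@H]1CI
F3 | step 5 | 2-isobutyryl-4,4-dimethyl-6-{[(2R,3R)-3-methyl-3-(4-methylpent-3-en-1-yl)oxiran-2-yl]methyl}cyclohexane-1,3,5-trione (dienol form) | CC(C)=CCC[C@@](C)(O1)[C@H]1CC2=C(O)C(C)(C)C(O)=C(C(=O)C(C)C)C2=O
F4 | step 6 | (5R)-2-methoxy-5-methyl-5-vinyltetrahydrofuran (both anomers) | COC1CC[C@@](C)(O1)C=C
F5 | step 6 | (2S)-7-[(Z)-1-hydroxy-2-methylpropylidene]-2-[(2R)-5-methoxy-2-methyloxolan-2-yl]-5,5-dimethyl-2,3-dihydro-1-benzofuran-4,6(5H,7H)-dione | COC1CC[C@@](C)(O1)[C@@H]3CC2=C(O3)/C(=C(/O)C(C)C)C(=O)C(C)(C)C2=O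
F6 | step 7 | (2S)-2-[(2R)-2-hydroxyhex-5-en-2-yl]-7-[(Z)-1-hydroxy-2-methylpropylidene]-5,5-dimethyl-2,3-dihydro-1-benzofuran-4,6(5H,7H)-dione | C=CCC[C@@](C)(O)[C@@H]1CC2=C(O1)/C(=C(/O)C(C)C)C(=O)C(C)(C)C2=O
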